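**Strateg**y

Everything rests on cutting the pyran ring at C4–C4a while leaving the C2–O1 bond intact. C2 is a tertiary aryl ether carbon that is also allylic to C3=C4, so its configuration would be lost if C2–O1 ionised or the pyran ring opened. Closing the ring at the other end avoids this. In the key step Ph3PAuNTf2, a monovalent gold π-acid, activates the terminal alkyne of an (S)-tertiary propargylic aryl ether and the free ortho arene carbon attacks 6-endo-dig, giving the 2H-chromene with C3=C4 in one operation. The precursor carries a 3-silyloxypropyl arm at C2 and a silylated O6; (2S,3S)-epoxygeraniol supplies both stereocentres.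

Key step: step 9

Remark: the chromene is numbered O1, C2 to C8a and the side chain C1′ to C12′ outward from C2; by CIP analysis the target is S at C2 and S at C8′, and both centres are traced to C3 of (2S,3S)-2,3-epoxygeraniol, whose C3–O bond is never broken.

**Route**

Step 1
Reactants: 1 geraniol
Product: 2 [(2S,3S)-3-methyl-3-(4-methylpent-3-en-1-yl)oxiran-2-yl]methanol
Conditions: Ti(OiPr)4 (5 mol %), L-(+)-diethyl tartrate (6 mol %), t-BuOOH (isooctane), 4 Å molecular sieves, CH2Cl2, −20 °C
Reagents that add atoms: tert-butyl hydroperoxide, CC(C)(C)OO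
Why: Sharpless asymmetric epoxidation: the allylic hydroxyl binds the substrate to the Ti(OiPr)4/tartrate catalyst, which delivers the peroxide oxygen to the single alkene face selected by the L-(+)-tartrate ligand and so sets 2S,3S, while the remote trisubstituted alkene has no directing group and is left alone.

Step 2
Reactants: 2 [(2S,3S)-3-methyl-3-(4-methylpent-3-en-1-yl)oxiran-2-yl]methanol
Product: 3 (2S,3R)-3-(chloromethyl)-2-methyl-2-(4-methylpent-3-en-1-yl)oxirane
Conditions: PPh3, CCl4, NaHCO3 (cat.), reflux
Reagents that add atoms: carbon tetrachloride, ClC(Cl)(Cl)Cl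
Why: Appel chlorination replaces the primary hydroxyl by chloride in a neutral SN2 process at the CH2 group only, so the epoxide and both stereocentres are untouched (the new descriptor at the CH carbon is a priority change, not an inversion).

Step 3
Reactants: 3 (2S,3R)-3-(chloromethyl)-2-methyl-2-(4-methylpent-3-en-1-yl)oxirane
Product: 5 (3S)-3,7-dimethyloct-6-en-1-yn-3-ol, via chlorovinyl carbinol lithium alkoxide 4 (not isolated)
Conditions: n-BuLi (3.3 equiv), THF, −40 °C; aq. NH4Cl
Reagents that add atoms: none
Why: Base-induced eliminative opening of a 2,3-epoxy chloride: deprotonation next to chlorine opens the epoxide at the C–O bond of the CH carbon, a second dehydrochlorination gives the alkyne, and because the C–O bond at the quaternary carbon is never broken the tertiary carbinol keeps the S configuration set in step 1.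

Step 4
Reactants: 5 (3S)-3,7-dimethyloct-6-en-1-yn-3-ol
Product: 7 (4S)-4-methylhex-5-yne-1,4-diol, via hydroxy aldehyde 6 (not isolated)
Conditions: O3, CH2Cl2/MeOH, −78 °C (Sudan Red 7B as end-point indicator); then NaBH4, −78 to 0 °C
Reagents that add atoms: ozone, [O-][O+]=O
Why: Ozonolysis with reductive work-up: the electron-rich trisubstituted alkene reacts with ozone far faster than the terminal alkyne, the dye marks the end-point, and borohydride reduces the peroxidic intermediates and the aldehyde to the primary alcohol without touching the stereocentre.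

Step 5
Reactants: 7 (4S)-4-methylhex-5-yne-1,4-diol
Product: 8 (3S)-6-[(tert-butyldimethylsilyl)oxy]-3-methylhex-1-yn-3-ol
Conditions: TBSCl (1.05 equiv), imidazole, CH2Cl2, 0 °C
Reagents that add atoms: tert-butyldimethylsilyl chloride, CC(C)(C)[Si](C)(C)Cl
Why: Selective silylation: the primary hydroxyl reacts much faster than the hindered tertiary propargylic one, which stays free for the O-arylation.

Step 6
Reactants: 9 4-iodo-3-methylphenol
Product: 10 (4-iodo-3-methylphenoxy)triisopropylsilane
Conditions: TIPSCl, imidazole, DMF, rt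
Reagents that add atoms: triisopropylsilyl chloride, CC(C)[Si](Cl)(C(C)C)C(C)C
Why: Standard phenol silylation; the bulky triisopropylsilyl ether is chosen because it should survive the acid, hydride and palladium chemistry that follows and is removed by fluoride at the very end.

Step 7
Reactants: 10 (4-iodo-3-methylphenoxy)triisopropylsilane; 11 1,3,5-trimethoxybenzene
Product: 13 [2-methyl-4-(triisopropylsilyloxy)phenyl](2,4,6-trimethoxyphenyl)iodonium 4-methylbenzenesulfonate, via aryl hydroxy(tosyloxy)iodane 12 (not isolated)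
Conditions: mCPBA, TsOH·H2O, MeCN, 40 °C; then 11, rt
Reagents that add atoms: 4-methylbenzenesulfonic acid monohydrate, Cc1ccc(cc1)S(=O)(=O)O.O
Why: One-pot diaryliodonium salt synthesis: the peracid oxidises the aryl iodide to a trivalent iodine species captured by tosylate, and this electrophile substitutes the very electron-rich trimethoxybenzene at carbon, giving a salt whose trimethoxyphenyl group serves as the non-transferred auxiliary.

Step 8
Reactants: 8 (3S)-6-[(tert-butyldimethylsilyl)oxy]-3-methylhex-1-yn-3-ol; 13 [2-methyl-4-(triisopropylsilyloxy)phenyl](2,4,6-trimethoxyphenyl)iodonium 4-methylbenzenesulfonate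
Product: 14 tert-butyl({(4S)-4-methyl-4-[2-methyl-4-(triisopropylsilyloxy)phenoxy]hex-5-yn-1-yl}oxy)dimethylsilane
Conditions: NaH (1.1 equiv), toluene, 0 °C to rt; then 13, rt to 40 °C
Reagents that add atoms: none
Why: Metal-free O-arylation of a tertiary alkoxide with a diaryliodonium salt: the alkoxide exchanges with tosylate at iodine and ligand coupling transfers the less electron-rich, ortho-methylated aryl group to oxygen while 2-iodo-1,3,5-trimethoxybenzene departs, and since only the aryl–O bond is formed the carbinol carbon keeps its S configuration.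

Step 9
Reactants: 14 tert-butyl({(4S)-4-methyl-4-[2-methyl-4-(triisopropylsilyloxy)phenoxy]hex-5-yn-1-yl}oxy)dimethylsilane
Product: 15 tert-butyl{3-[(2S)-2,8-dimethyl-6-(triisopropylsilyloxy)-2H-chromen-2-yl]propoxy}dimethylsilane
Conditions: Ph3PAuNTf2 (3 mol %), CH2Cl2, rt, dark
Reagents that add atoms: none
Why: Ph3PAuNTf2 coordinates the terminal alkyne as a π-acid, the arene carbon ortho to the ether oxygen (future C4a) adds anti to the metal at the terminal alkyne carbon (future C4) in a Friedel–Crafts-type step, and rearomatisation followed by protodemetalation at C3 releases the 2H-chromene and the catalyst. The closest known reaction type is the intramolecular hydroarylation of aryl propargyl ethers to 2H-chromenes with monovalent gold or platinum π-acids, which is established for terminal alkynes and for tertiary propargylic ethers. The pyran ring closes in the 6-endo-dig mode by forming C4–C4a. No stereocentre is created, and C2 is a spectator because the C2–O1 bond is never broken, unlike in a thermal propargyl Claisen sequence, which passes through a planar dienone, so the configuration from step 1 is carried through unchanged. The step needs 6-endo over 5-exo closure and attack at C4a only: the first is the normal preference of aryl propargyl ethers with a terminal alkyne, and the second is secured because O1 directs ortho and the other ortho carbon (C8) carries the methyl group. The side chain is kept saturated and its hydroxyl silylated so that neither 1,6-enyne cycloisomerisation nor hydroalkoxylation can compete, and room temperature and exclusion of light guard the product against electrocyclic ring opening.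

Step 10
Reactants: 15 tert-butyl{3-[(2S)-2,8-dimethyl-6-(triisopropylsilyloxy)-2H-chromen-2-yl]propoxy}dimethylsilane
Product: 16 3-[(2S)-2,8-dimethyl-6-(triisopropylsilyloxy)-2H-chromen-2-yl]propan-1-ol
Conditions: AcOH/THF/H2O (3:1:1), rt, dark
Reagents that add atoms: none
Why: Acid-catalysed hydrolysis of a primary alkyl silyl ether: the unhindered alkyl tert-butyldimethylsilyl ether is cleaved by dilute acetic acid whereas the hindered aryl triisopropylsilyl ether should be inert, and an acid this weak cannot protonate O1 and ionise the C2–O1 bond.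

Step 11
Reactants: 16 3-[(2S)-2,8-dimethyl-6-(triisopropylsilyloxy)-2H-chromen-2-yl]propan-1-ol
Product: 17 3-[(2S)-2,8-dimethyl-6-(triisopropylsilyloxy)-2H-chromen-2-yl]propanal
Conditions: Dess–Martin periodinane, pyridine, CH2Cl2, 0 °C to rt
Reagents that add atoms: none
Why: Dess–Martin oxidation under buffered conditions stops at the aldehyde and should not affect the electron-rich chromene or the aryl silyl ether.

Step 12
Reactants: 17 3-[(2S)-2,8-dimethyl-6-(triisopropylsilyloxy)-2H-chromen-2-yl]propanal
Product: 18 ethyl (2E)-5-[(2S)-2,8-dimethyl-6-(triisopropylsilyloxy)-2H-chromen-2-yl]-2-methylpent-2-enoate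
Conditions: Ph3P=C(Me)CO2Et, CH2Cl2, rt to 40 °C
Reagents that add atoms: ethyl 2-(triphenylphosphoranylidene)propanoate, CCOC(=O)C(C)=P(c1ccccc1)(c1ccccc1)c1ccccc1
Why: Wittig olefination with a stabilised ylide: reversible oxaphosphetane formation favours the E-trisubstituted enoate, which fixes the C3′=C4′ geometry and brings in C4′, its methyl group and C5′.

Step 13
Reactants: 18 ethyl (2E)-5-[(2S)-2,8-dimethyl-6-(triisopropylsilyloxy)-2H-chromen-2-yl]-2-methylpent-2-enoate
Product: 19 (2E)-5-[(2S)-2,8-dimethyl-6-(triisopropylsilyloxy)-2H-chromen-2-yl]-2-methylpent-2-en-1-ol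
Conditions: i-Bu2AlH (2.5 equiv), CH2Cl2, −78 °C; aq. potassium sodium tartrate
Reagents that add atoms: none
Why: 1,2-Reduction of the conjugated ester with diisobutylaluminium hydride gives the allylic alcohol without touching the alkenes or the aryl silyl ether.

Step 14
Reactants: 19 (2E)-5-[(2S)-2,8-dimethyl-6-(triisopropylsilyloxy)-2H-chromen-2-yl]-2-methylpent-2-en-1-ol
Product: 20 (2S)-2-[(3E)-5-bromo-4-methylpent-3-en-1-yl]-2,8-dimethyl-6-(triisopropylsilyloxy)-2H-chromene
Conditions: CBr4, PPh3, 2,6-lutidine, CH2Cl2, −20 to 0 °C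
Reagents that add atoms: carbon tetrabromide, BrC(Br)(Br)Br
Why: Appel bromination: SN2 displacement of the alkoxyphosphonium group at the primary allylic carbon under buffered conditions should give the bromide without allylic transposition or loss of alkene geometry.

Step 15
Reactants: 5 (3S)-3,7-dimethyloct-6-en-1-yn-3-ol
Product: 21 (1E,3S)-3,7-dimethyl-1-(tributylstannyl)octa-1,6-dien-3-ol
Conditions: Bu3SnH, PdCl2(PPh3)2 (2 mol %), THF, 0 °C to rt
Reagents that add atoms: tributyltin hydride, CCCC[SnH](CCCC)CCCC
Why: PdCl2(PPh3)2-catalysed hydrostannation: syn addition of Sn–H across the terminal alkyne places tin on the unhindered terminal carbon (the quaternary carbinol centre blocks the internal position) and gives the E-alkenylstannane, while the trisubstituted alkene and the stereocentre are not involved.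

Step 16
Reactants: 20 (2S)-2-[(3E)-5-bromo-4-methylpent-3-en-1-yl]-2,8-dimethyl-6-(triisopropylsilyloxy)-2H-chromene; 21 (1E,3S)-3,7-dimethyl-1-(tributylstannyl)octa-1,6-dien-3-ol
Product: 22 (2S)-2-[(3E,6E,8S)-8-hydroxy-4,8,12-trimethyltrideca-3,6,11-trien-1-yl]-2,8-dimethyl-6-(triisopropylsilyloxy)-2H-chromene
Conditions: Pd2(dba)3 (2.5 mol %), AsPh3 (10 mol %), THF, 40 °C, dark
Reagents that add atoms: none
Why: Stille coupling of an allylic bromide with an alkenylstannane: oxidative addition to zerovalent palladium, transmetalation and reductive elimination at the less hindered CH2 terminus form C5′–C6′ with retention of both alkene geometries, and the chromene C2–O1 bond should not ionise because it lies close to the plane of C3=C4 and cannot align for π-allyl formation.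

Step 17
Reactants: 22 (2S)-2-[(3E,6E,8S)-8-hydroxy-4,8,12-trimethyltrideca-3,6,11-trien-1-yl]-2,8-dimethyl-6-(triisopropylsilyloxy)-2H-chromene
Product: 23 (2S)-2-[(3E,6E,8S)-8-hydroxy-4,8,12-trimethyltrideca-3,6,11-trien-1-yl]-2,8-dimethyl-2H-chromen-6-ol
Conditions: Bu4NF, AcOH (1:1), THF, 0 °C
Reagents that add atoms: none
Why: Fluoride-mediated cleavage of the aryl silyl ether, buffered with acetic acid so that the skipped diene is not isomerised and neither the tertiary allylic alcohol nor the C2–O1 bond is ionised, releases the phenol.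

**Compound list**

1 | geraniol, (2E)-3,7-dimethylocta-2,6-dien-1-ol | CC(C)=CCC/C(C)=C/CO | starting material
2 | [(2S,3S)-3-methyl-3-(4-methylpent-3-en-1-yl)oxiran-2-yl]methanol | CC(C)=CCC[C@]1(C)O[C@H]1CO | intermediate
3 | (2S,3R)-3-(chloromethyl)-2-methyl-2-(4-methylpent-3-en-1-yl)oxirane | CC(C)=CCC[C@]1(C)O[C@H]1CCl | intermediate
4 | (3S)-1-chloro-3,7-dimethylocta-1,6-dien-3-ol, present as its lithium alkoxide (C1=C2 geometry not controlled and of no consequence) | CC(C)=CCC[C@](C)(O)C=CCl | intermediate
5 | (3S)-3,7-dimethyloct-6-en-1-yn-3-ol | C#C[C@@](C)(O)CCC=C(C)C | intermediate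
6 | (4S)-4-hydroxy-4-methylhex-5-ynal | C#C[C@@](C)(O)CCC=O | intermediate
7 | (4S)-4-methylhex-5-yne-1,4-diol | C#C[C@@](C)(O)CCCO | intermediate
8 | (3S)-6-[(tert-butyldimethylsilyl)oxy]-3-methylhex-1-yn-3-ol | C#C[C@@](C)(O)CCCO[Si](C)(C)C(C)(C)C | intermediate
9 | 4-iodo-3-methylphenol | Cc1cc(O)ccc1I | starting material
10 | (4-iodo-3-methylphenoxy)triisopropylsilane | Cc1cc(O[Si](C(C)C)(C(C)C)C(C)C)ccc1I | intermediate
11 | 1,3,5-trimethoxybenzene | COc1cc(OC)cc(OC)c1 | starting material
12 | hydroxy[2-methyl-4-(triisopropylsilyloxy)phenyl](tosyloxy)-λ3-iodane | Cc1cc(O[Si](C(C)C)(C(C)C)C(C)C)ccc1I(O)OS(=O)(=O)c1ccc(C)cc1 | intermediate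
13 | [2-methyl-4-(triisopropylsilyloxy)phenyl](2,4,6-trimethoxyphenyl)iodonium 4-methylbenzenesulfonate | Cc1cc(O[Si](C(C)C)(C(C)C)C(C)C)ccc1[I+]c1c(OC)cc(OC)cc1OC.Cc1ccc(cc1)S(=O)(=O)[O-] | intermediate
14 | tert-butyl({(4S)-4-methyl-4-[2-methyl-4-(triisopropylsilyloxy)phenoxy]hex-5-yn-1-yl}oxy)dimethylsilane (key-step precursor) | C#C[C@](C)(CCCO[Si](C)(C)C(C)(C)C)Oc1ccc(O[Si](C(C)C)(C(C)C)C(C)C)cc1C | intermediate
15 | tert-butyl{3-[(2S)-2,8-dimethyl-6-(triisopropylsilyloxy)-2H-chromen-2-yl]propoxy}dimethylsilane (key-step product) | CC(C)(C)[Si](C)(C)OCCC[C@@]1(C)C=Cc2cc(O[Si](C(C)C)(C(C)C)C(C)C)cc(C)c2O1 | intermediate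
16 | 3-[(2S)-2,8-dimethyl-6-(triisopropylsilyloxy)-2H-chromen-2-yl]propan-1-ol | OCCC[C@@]1(C)C=Cc2cc(O[Si](C(C)C)(C(C)C)C(C)C)cc(C)c2O1 | intermediate
17 | 3-[(2S)-2,8-dimethyl-6-(triisopropylsilyloxy)-2H-chromen-2-yl]propanal | O=CCC[C@@]1(C)C=Cc2cc(O[Si](C(C)C)(C(C)C)C(C)C)cc(C)c2O1 | intermediate
18 | ethyl (2E)-5-[(2S)-2,8-dimethyl-6-(triisopropylsilyloxy)-2H-chromen-2-yl]-2-methylpent-2-enoate | CCOC(=O)/C(C)=C/CC[C@@]1(C)C=Cc2cc(O[Si](C(C)C)(C(C)C)C(C)C)cc(C)c2O1 | intermediate
19 | (2E)-5-[(2S)-2,8-dimethyl-6-(triisopropylsilyloxy)-2H-chromen-2-yl]-2-methylpent-2-en-1-ol | OC/C(C)=C/CC[C@@]1(C)C=Cc2cc(O[Si](C(C)C)(C(C)C)C(C)C)cc(C)c2O1 | intermediate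
20 | (2S)-2-[(3E)-5-bromo-4-methylpent-3-en-1-yl]-2,8-dimethyl-6-(triisopropylsilyloxy)-2H-chromene | BrC/C(C)=C/CC[C@@]1(C)C=Cc2cc(O[Si](C(C)C)(C(C)C)C(C)C)cc(C)c2O1 | intermediate
21 | (1E,3S)-3,7-dimethyl-1-(tributylstannyl)octa-1,6-dien-3-ol | CCCC[Sn](CCCC)(CCCC)/C=C/[C@@](C)(O)CCC=C(C)C | intermediate
22 | (2S)-2-[(3E,6E,8S)-8-hydroxy-4,8,12-trimethyltrideca-3,6,11-trien-1-yl]-2,8-dimethyl-6-(triisopropylsilyloxy)-2H-chromene | CC(C)=CCC[C@](C)(O)/C=C/C/C(C)=C/CC[C@@]1(C)C=Cc2cc(O[Si](C(C)C)(C(C)C)C(C)C)cc(C)c2O1 | intermediate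
23 | (2S)-2-[(3E,6E,8S)-8-hydroxy-4,8,12-trimethyltrideca-3,6,11-trien-1-yl]-2,8-dimethyl-2H-chromen-6-ol | CC(C)=CCC[C@](C)(O)/C=C/C/C(C)=C/CC[C@@]1(C)C=Cc2cc(O)cc(C)c2O1 | target

**Summary**

Total step count: 17.
Longest linear sequence: 14 steps from geraniol (steps 1 to 5, 8 to 14, 16 and 17); steps 6 and 7 (iodonium salt) and step 15 (stannane) are side branches.

**Steps most likely to fail**

Step 9, the ring closure. What may go wrong: closure in the 5-exo mode, ionisation of the tertiary propargylic C–O bond by the Lewis-acidic catalyst with loss of the phenol or erosion of enantiomeric purity, or slow turnover because the attacking carbon is meta to the silyloxy group. Fallback, setting out from 14 and returning at 15: heating 14 in N,N-diethylaniline at about 180 °C should trigger the classical propargyl Claisen rearrangement, hydrogen shift and oxa-6π electrocyclisation. This metal-free sequence can only give the six-membered ring but loses the configuration at C2, so the racemic chromene F4 would be separated by preparative HPLC on a polysaccharide-based chiral stationary phase into 15 and its (R)-enantiomer F5. F5 could be re-equilibrated thermally to the racemate and recycled.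

Step 8, the O-arylation. What may go wrong: ortho-deprotonation of the electron-rich iodonium salt to an aryne and hence regioisomeric ethers, attack of the alkoxide at silicon of the aryl silyl ether, or slow ligand coupling with the hindered tertiary alkoxide. Fallback, setting out from 8 and returning at 14: the potassium alkoxide of 8 (KN(SiMe3)2, THF/DMF, 0 °C to rt) is arylated by nucleophilic aromatic substitution on commercial 4-fluoro-3-methylbenzaldehyde (Cc1cc(C=O)ccc1F) to give 4-{[(3S)-6-(tert-butyldimethylsilyloxy)-3-methylhex-1-yn-3-yl]oxy}-3-methylbenzaldehyde F1. Baeyer–Villiger oxidation with mCPBA in CH2Cl2 gives the aryl formate F2, methanolysis (K2CO3, MeOH, 0 °C) gives the phenol F3, and silylation (TIPSCl, imidazole, DMF) gives 14. The carbinol C–O bond is again never broken, so the S configuration is kept.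

Step 16, the fragment coupling. What may go wrong: syn/anti isomerisation of the π-allyl intermediate that scrambles the C3′=C4′ geometry, coupling at the branched allyl terminus, or protodestannylation of 21. Fallback, setting out from 20 and 5 and returning at 22: CuI-mediated coupling of the terminal alkyne of 5 with the allylic bromide 20 (CuI, NaI, K2CO3, DMF, rt) gives the skipped enyne F6. Hydroxyl-directed trans-hydroalumination with NaAlH2(OCH2CH2OMe)2 (THF, 0 °C) and protonolysis should reduce only the propargylic alkyne to the E-alkene and give 22.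

Further compounds
F1 | step 8 | 4-{[(3S)-6-(tert-butyldimethylsilyloxy)-3-methylhex-1-yn-3-yl]oxy}-3-methylbenzaldehyde | C#C[C@](C)(CCCO[Si](C)(C)C(C)(C)C)Oc1ccc(C=O)cc1C
F2 | step 8 | 4-{[(3S)-6-(tert-butyldimethylsilyloxy)-3-methylhex-1-yn-3-yl]oxy}-3-methylphenyl formate | C#C[C@](C)(CCCO[Si](C)(C)C(C)(C)C)Oc1ccc(OC=O)cc1C
F3 | step 8 | 4-{[(3S)-6-(tert-butyldimethylsilyloxy)-3-methylhex-1-yn-3-yl]oxy}-3-methylphenol | C#C[C@](C)(CCCO[Si](C)(C)C(C)(C)C)Oc1ccc(O)cc1C
F4 | step 9 | racemic tert-butyl{3-[2,8-dimethyl-6-(triisopropylsilyloxy)-2H-chromen-2-yl]propoxy}dimethylsilane | CC(C)(C)[Si](C)(C)OCCCC1(C)C=Cc2cc(O[Si](C(C)C)(C(C)C)C(C)C)cc(C)c2O1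
F5 | step 9 | tert-butyl{3-[(2R)-2,8-dimethyl-6-(triisopropylsilyloxy)-2H-chromen-2-yl]propoxy}dimethylsilane | CC(C)(C)[Si](C)(C)OCCC[C@]1(C)C=Cc2cc(O[Si](C(C)C)(C(C)C)C(C)C)cc(C)c2O1
F6 | step 16 | (2S)-2-[(3E,8S)-8-hydroxy-4,8,12-trimethyltrideca-3,11-dien-6-yn-1-yl]-2,8-dimethyl-6-(triisopropylsilyloxy)-2H-chromene | CC(C)=CCC[C@](C)(O)C#CC/C(C)=C/CC[C@@]1(C)C=Cc2cc(O[Si](C(C)C)(C(C)C)C(C)C)cc(C)c2O1
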